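Numbers refer to the compound list after the steps. Ar = 4-methoxy-3,5-bis(3-methylbut-2-en-1-yl)phenyl. Ring positions are given in chroman-4-one numbering throughout; in the pyranones 7–10 the ring carbons C5 and C6 are the future C4a and C8a.

## Analysis of the target

Target 14 is a flavanone: a chroman-4-one in which benzene ring A (C4a, C5–C8, C8a, hydroxyl on C7) is fused to the oxygen heterocycle ring C (O1, C2, C3, C4), and C2 carries aryl ring B with a 4'-methoxy group flanked by two prenyl groups. C2 is the only stereocentre and must be S; it is benzylic, bonded to O1 and β to the C4 ketone, and no second centre exists to relay or correct it. This is the weak point of every flavanone: enolisation at C3 lets the phenoxide O1 leave, ring C opens to the 2'-hydroxychalcone and recloses without stereocontrol, so base and strong or hot acid must be kept away once the chromanone exists. The other sensitive groups are the free C7 phenol and the two trisubstituted alkenes, which react with protic acid, halonium, sulfenyl and peracid reagents and can cyclise onto the neighbouring methoxy oxygen with loss of the methyl group. The difficulty is therefore not the skeleton but to set C2 as one enantiomer and then never to expose the O1–C2/C3–H array to equilibrating conditions, with two nucleophilic alkenes present from an early stage. The route rests on the fact that O1, C2 with its aryl group, C3, C4, C4a and C8a form a 2-aryl-2,3-dihydro-4H-pyran-4-one, a ring that a catalytic asymmetric aldehyde–diene cycloaddition builds from a simple aryl aldehyde. Its enone C4a=C8a is then the two-carbon edge on which C5–C8 of ring A, with oxygen on C7, can be annulated without base, so that the chromanone appears only in the last step.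

## Retrosynthetic reasoning

**Ring A (14 to 10 and 5).** The bonds C4a–C5 and C8–C8a of 14 are cut. This takes C5–C8 and the C7 oxygen back to diene 5 and leaves sulfoxide 10, a dihydropyranone with a phenylsulfinyl group on C4a. The cut is made here because the C4a=C8a alkene is polarised with C8a electrophilic: the nucleophilic CH2 terminus of 5 must bond to C8a, and the silyloxy carbon then becomes C7, where the hydroxyl is needed. An arene lies two oxidation levels above a cyclohexene. One level comes from eliminating the methoxy group that 5 brings to C5; the other comes from the sulfinyl group, which also activates the dienophile and leaves by thermal syn-elimination. The forward reaction must run cycloaddition, unmasking of the C5=C6–C7=O enone and sulfoxide elimination in that order (11, 12, 13). The gain is that the phenol is formed free and the flavanone arises in the final operation, without base.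

**Sulfur at C4a (10 to 9 to 8 to 7).** The S–O, C4a–S and C4a–I bonds are removed in turn. The detour through iodide 8 is preferred to direct sulfenylation, because electrophilic sulfur reagents would add to the prenyl alkenes. C4a of 7 is the α-carbon of a vinylogous ester and should take a mild iodine electrophile selectively; the C–S bond is then made by cross-coupling with a nucleophilic sulfur partner. None of these operations involves C2 or C3.

**Ring C (7 to 4 and 5), the strategic cut.** Ring C is disconnected at C2–C3 and O1–C8a, giving aldehyde 4 and a second molecule of diene 5. The stereochemical problem becomes face selection at an aldehyde carbonyl, for which chiral Lewis acid catalysis is well developed. The C2–O1 bond comes from the aldehyde oxygen itself, so it is never made by a reversible conjugate addition. Cutting O1–C2 or C2–aryl instead would bring back phenoxide conjugate addition, or conjugate arylation on a ring that already holds the phenol. The forward step must add the diene terminus to one face of 4 (through 6) and close the ring with loss of the methoxy and silyl groups.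

**Ring B side chains (4 to 2 and 3, 2 to 1).** The two aryl–CH2 bonds of 4 are cut to dibromide 2 and two molecules of boronate 3. Both prenyl groups are installed in one operation on a symmetrical substrate, and the only selectivity needed is linear against branched transfer of the allylic group. Dibromide 2 comes from commercial phenol 1 by O-methylation, done first because a free phenol between the reacting positions would interfere with the coupling.

## Alternatives that were turned down

**Alternative 1:** Only C2–C3 is disconnected and ring A is bought ready-made.
- Precursor: the cyclic enol acetal 2-Ar-4-methylene-7-(triisopropylsilyloxy)-4H-1,3-benzodioxin A1, from aldehyde 4 and a ring-A salicylate unit by acetalisation and carbonyl methylenation.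
- Key step: a chiral Lewis acid ionises the acetal C–O bond on the enol side, and the aryloxy oxocarbenium ion and the metal enolate recombine through carbon (Petasis–Ferrier rearrangement) to give the silyl-protected flavanone A2.
- For: it is convergent and short (about five steps), and it needs no construction of ring A.
- Against: the acetal centre of A1 is destroyed on ionisation, so the configuration of A2 must be imposed on the recombination of an ion pair. The cation is stabilised twice (by the aryloxy oxygen and by the electron-rich aryl group), lives long and rotates freely, and catalyst-controlled enantioselective versions of this rearrangement are not established. The same Lewis acid can re-ionise A2 at C2–O1 or open it to the chalcone, and the final desilylation needs fluoride, which is a base toward a flavanone.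
- Comparison: it is stronger than the chosen route in step count and in avoiding an uncertain benzannulation, but weaker at the one stereocentre. The chosen route places the stereochemical burden on a cycloaddition class with broad precedent for aryl aldehydes and pays with more steps afterwards.

**Alternative 2:** O1–C2 and C3–C4 are cut.
- Precursors: styrene A3 (2-methoxy-1,3-bis(3-methylbut-2-en-1-yl)-5-vinylbenzene) and salicylaldehyde A4 (2-hydroxy-4-(triisopropylsilyloxy)benzaldehyde).
- Key step: A4 is converted with an orthoformate and a chiral Brønsted acid into a 4-methoxy ortho-quinone methide (an oxocarbenium ion), which adds to the styrene in an inverse-demand [4+2] reaction to give the cis-chroman A5.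
- For: two bonds and ring C form in one step from two simple pieces, ring A stays intact, and the racemic reaction type with styrenes is well known.
- Against:
  - The heterodiene is a strong carbon electrophile, and A3 holds two trisubstituted alkenes that are at least as nucleophilic as its vinyl group. The para methoxy group is twisted out of conjugation by its two ortho substituents, so the vinyl group does not have the reactivity of a 4-methoxystyrene. Chemoselectivity is doubtful.
  - A5 has the wrong oxidation level at C4. Turning the benzylic methyl ether into the ketone requires oxidants that also attack the allylic and benzylic positions of prenylated, electron-rich arenes.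
  - The C4 stereocentre is made only to be destroyed, and two or three steps follow the key step.
- Comparison: it is more convergent and more economical in ring construction. The chosen route has no such conflict, since its electrophiles are either bound to the aldehyde or mild and buffered.

**Alternative 3:** C3–C4 and O1–C8a are cut; O1–C8a is made by nucleophilic aromatic substitution.
- Precursors: allyl (S)-3-Ar-3-hydroxypropanoate A6, available from 4 by dependable asymmetric chemistry, and methyl 2-fluoro-4-(methoxymethoxy)benzoate A7.
- Key step: the dianion of A6 is C-acylated by A7, and the alkoxide then displaces the fluoride ortho to the new ketone to give keto ester A8. Palladium-catalysed deallylation with decarboxylation and acid removal of the acetal protecting group would finish the synthesis.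
- For: the stereocentre comes from very reliable chemistry, the oxygen is already on C2 so that bond is never formed or broken later, ring A is purchased, and the length is comparable (about seven steps).
- Against: every bond is formed under strongly basic conditions. The dianion of a benzylic β-hydroxy ester is prone to retro-aldol cleavage, and C- against O-acylation is uncertain. Once ring C is closed, A8 is a β-keto ester whose enolate lies next to C2 and can expel the phenoxide O1, which is exactly the equilibrium that racemises flavanones, and base is still present. The decarboxylation forms the C3 enolate once more.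
- Comparison: on the source of chirality and on not having to build ring A it is equal or stronger. The chosen route offers an endgame free of enolate chemistry at C3 and a phenol that never needs a protecting group.

Key step: step 3

Assumption: the (S)-BINOL titanate is taken to direct the diene to the Si face of aldehyde 4, as this catalyst family does with benzaldehyde-type substrates; if a calibration run showed the opposite sense, (R)-BINOL would be used with no other change.

## Steps

**Step 1**
Reactants: 1 3,5-dibromo-4-hydroxybenzaldehyde
Product: 2 3,5-dibromo-4-methoxybenzaldehyde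
Conditions: MeI, K2CO3, DMF, rt
Reagents that add atoms: iodomethane, CI
Why: Williamson ether synthesis; the phenol is acidified by two ortho bromines and the para formyl group, so carbonate suffices, and the acidic proton is removed before the coupling.

**Step 2**
Reactants: 2 3,5-dibromo-4-methoxybenzaldehyde; 3 4,4,5,5-tetramethyl-2-(3-methylbut-2-en-1-yl)-1,3,2-dioxaborolane (two equivalents enter the product)
Product: 4 4-methoxy-3,5-bis(3-methylbut-2-en-1-yl)benzaldehyde
Conditions: Pd(OAc)2, t-BuXPhos, K3PO4 (aq), THF, 40 °C
Reagents that add atoms: none
Why: Twofold Suzuki–Miyaura coupling of an allylic boronate; the bulky di-tert-butyl biaryl phosphine disfavours the tertiary σ-allyl palladium complex, so reductive elimination should occur from the primary σ-prenyl isomer and give the linear product. Phosphate as base leaves the aldehyde, which has no α-hydrogen, untouched.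

**Step 3**
Reactants: 4 4-methoxy-3,5-bis(3-methylbut-2-en-1-yl)benzaldehyde; 5 (E)-1-methoxy-3-(trimethylsilyloxy)buta-1,3-diene
Product: 7 (S)-2-[4-methoxy-3,5-bis(3-methylbut-2-en-1-yl)phenyl]-2,3-dihydro-4H-pyran-4-one, via silylated aldol adduct 6 (not isolated)
Conditions: (S)-BINOL (20 mol%), Ti(OiPr)4 (10 mol%), 4 Å MS, Et2O, −20 °C; then TFA, CH2Cl2, 0 °C
Reagents that add atoms: none
Why: This is a catalytic asymmetric hetero-Diels–Alder reaction of an aryl aldehyde with a 1-methoxy-3-silyloxy diene, run in its stepwise Mukaiyama aldol–cyclisation form, which is the closest known reaction type and is well precedented for benzaldehydes. The BINOL complex of tetravalent titanium binds the aldehyde oxygen, the unsubstituted CH2 terminus of 5 adds to the carbonyl carbon to form C2–C3, and silyl transfer to the alkoxide releases the catalyst and gives 6. Trifluoroacetic acid then cleaves the silyl ether, and the C2 hydroxyl closes ring C by 6-endo-trig conjugate addition to the methoxy-bearing enone carbon (the future C8a) followed by loss of methanol, which forms O1–C8a; a concerted [4+2] path would give the same product after the same acid treatment. C2 is set in the C–C bond-forming event by the catalyst alone: (S)-BINOL is expected to block the Re face so that the diene adds to the Si face, which gives S, and no later step touches this centre. Only face selectivity is needed, because the polarity of the diene fixes the regiochemistry. The aldehyde supports this: it has no α-hydrogen, its ortho positions are free and the prenyl groups sit meta to the carbonyl, so it should behave like benzaldehyde. The methoxy group, twisted by its two ortho substituents, donates little, so the carbonyl stays electrophilic; the isolated alkenes do not react with the diene or the mild Lewis acid, and the acid stage is kept short and cold to spare them.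

**Step 4**
Reactants: 7 (S)-2-Ar-2,3-dihydro-4H-pyran-4-one
Product: 8 (S)-2-Ar-5-iodo-2,3-dihydro-4H-pyran-4-one
Conditions: I2, pyridine, CH2Cl2, 0 °C to rt
Reagents that add atoms: iodine, II
Why: α-Iodination of an enone with iodine–pyridine; in this vinylogous ester the future C4a is the nucleophilic enol-ether carbon and is iodinated, after which pyridine removes the proton to restore the enone. Pyridine-buffered iodine is a weak electrophile toward isolated alkenes, and C2 is not involved.

**Step 5**
Reactants: 8 (S)-2-Ar-5-iodo-2,3-dihydro-4H-pyran-4-one
Product: 9 (S)-2-Ar-5-(phenylsulfanyl)-2,3-dihydro-4H-pyran-4-one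
Conditions: PhSH, Pd2(dba)3, Xantphos, iPr2NEt, 1,4-dioxane, 80 °C
Reagents that add atoms: thiophenol, Sc1ccccc1
Why: Palladium-catalysed C–S cross-coupling of a vinyl iodide with a thiol (zerovalent palladium with a wide-bite-angle bisphosphine); oxidative addition into an α-iodoenone is fast, and the C–S bond forms without any electrophilic sulfur reagent that would add to the prenyl groups. The amine base is too weak to enolise C3, so C2 is safe.

**Step 6**
Reactants: 9 (S)-2-Ar-5-(phenylsulfanyl)-2,3-dihydro-4H-pyran-4-one
Product: 10 (2S)-2-Ar-5-(phenylsulfinyl)-2,3-dihydro-4H-pyran-4-one (both configurations at sulfur)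
Conditions: H2O2 (30%, 1.1 equiv), (CF3)2CHOH, 0 °C to rt
Reagents that add atoms: hydrogen peroxide, OO
Why: Chemoselective oxidation of a sulfide to the sulfoxide by hydrogen peroxide activated through hydrogen bonding in hexafluoroisopropanol; sulfur is oxidised far faster than trisubstituted alkenes, and the hydrogen-bonded sulfoxide resists further oxidation. Both configurations at sulfur are acceptable because sulfur is removed in step 7.

**Step 7**
Reactants: 10 (2S)-2-Ar-5-(phenylsulfinyl)-2,3-dihydro-4H-pyran-4-one; 5 (E)-1-methoxy-3-(trimethylsilyloxy)buta-1,3-diene
Product: 14 (S)-7-hydroxy-2-[4-methoxy-3,5-bis(3-methylbut-2-en-1-yl)phenyl]chroman-4-one, via silyl enol ether cycloadduct 11 (not isolated), via sulfinyl enedione 12 (not isolated), via keto tautomer 13 (not isolated)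
Conditions: 5 (3 equiv), ZnBr2, CH2Cl2, −20 to 0 °C; TFA, 0 °C; NaHCO3 (aq); then PhMe, 50 °C
Reagents that add atoms: none
Why: Lewis-acid-promoted Diels–Alder reaction of a chelated α-sulfinyl enone, used as an ynone equivalent: the nucleophilic terminus of 5 attacks C8a, which places the silyloxy carbon at C7, and the suprafacial addition leaves sulfur on C4a cis to the hydrogen on C8a. Acid then unmasks the C5=C6–C7=O enone (loss of methanol and of the silyl group) before any elimination, so that the thermal sulfoxide syn-elimination can only take H-8a; this gives dienone 13, which tautomerises to the phenol. C2 is not involved and no base is present, so the flavanone should not open to the chalcone.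

## Compound list

1 | 3,5-dibromo-4-hydroxybenzaldehyde | O=Cc1cc(Br)c(O)c(Br)c1 | starting material
2 | 3,5-dibromo-4-methoxybenzaldehyde | COc1c(Br)cc(C=O)cc1Br | intermediate
3 | 4,4,5,5-tetramethyl-2-(3-methylbut-2-en-1-yl)-1,3,2-dioxaborolane (prenylboronic acid pinacol ester) | CC(C)=CCB1OC(C)(C)C(C)(C)O1 | starting material
4 | 4-methoxy-3,5-bis(3-methylbut-2-en-1-yl)benzaldehyde | COc1c(CC=C(C)C)cc(C=O)cc1CC=C(C)C | intermediate
5 | (E)-1-methoxy-3-(trimethylsilyloxy)buta-1,3-diene | CO/C=C/C(=C)O[Si](C)(C)C | starting material
6 | (S,E)-1-methoxy-5-[4-methoxy-3,5-bis(3-methylbut-2-en-1-yl)phenyl]-5-(trimethylsilyloxy)pent-1-en-3-one | COc1c(CC=C(C)C)cc([C@@H](O[Si](C)(C)C)CC(=O)/C=C/OC)cc1CC=C(C)C | intermediate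
7 | (S)-2-[4-methoxy-3,5-bis(3-methylbut-2-en-1-yl)phenyl]-2,3-dihydro-4H-pyran-4-one | COc1c(CC=C(C)C)cc([C@@H]2CC(=O)C=CO2)cc1CC=C(C)C | intermediate
8 | (S)-5-iodo-2-[4-methoxy-3,5-bis(3-methylbut-2-en-1-yl)phenyl]-2,3-dihydro-4H-pyran-4-one | COc1c(CC=C(C)C)cc([C@@H]2CC(=O)C(I)=CO2)cc1CC=C(C)C | intermediate
9 | (S)-2-[4-methoxy-3,5-bis(3-methylbut-2-en-1-yl)phenyl]-5-(phenylsulfanyl)-2,3-dihydro-4H-pyran-4-one | COc1c(CC=C(C)C)cc([C@@H]2CC(=O)C(Sc3ccccc3)=CO2)cc1CC=C(C)C | intermediate
10 | (2S)-2-[4-methoxy-3,5-bis(3-methylbut-2-en-1-yl)phenyl]-5-(phenylsulfinyl)-2,3-dihydro-4H-pyran-4-one, both configurations at sulfur | COc1c(CC=C(C)C)cc([C@@H]2CC(=O)C(S(=O)c3ccccc3)=CO2)cc1CC=C(C)C | intermediate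
11 | (2S)-5-methoxy-2-[4-methoxy-3,5-bis(3-methylbut-2-en-1-yl)phenyl]-4a-(phenylsulfinyl)-7-(trimethylsilyloxy)-2,3,4a,5,8,8a-hexahydro-4H-chromen-4-one, cis ring fusion, other centres as formed | COc1c(CC=C(C)C)cc([C@@H]2CC(=O)C3(S(=O)c4ccccc4)C(OC)C=C(O[Si](C)(C)C)CC3O2)cc1CC=C(C)C | intermediate
12 | (2S)-2-[4-methoxy-3,5-bis(3-methylbut-2-en-1-yl)phenyl]-4a-(phenylsulfinyl)-2,3,8,8a-tetrahydro-4H-chromene-4,7(4aH)-dione, cis ring fusion | COc1c(CC=C(C)C)cc([C@@H]2CC(=O)C3(S(=O)c4ccccc4)C=CC(=O)CC3O2)cc1CC=C(C)C | intermediate
13 | (S)-2-[4-methoxy-3,5-bis(3-methylbut-2-en-1-yl)phenyl]-2,3-dihydro-4H-chromene-4,7(8H)-dione (keto tautomer of 14) | COc1c(CC=C(C)C)cc([C@@H]2CC(=O)C3=C(O2)CC(=O)C=C3)cc1CC=C(C)C | intermediate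
14 | (S)-7-hydroxy-2-[4-methoxy-3,5-bis(3-methylbut-2-en-1-yl)phenyl]chroman-4-one | COc1c(CC=C(C)C)cc([C@@H]2CC(=O)c3ccc(O)cc3O2)cc1CC=C(C)C | target

## Step count and least certain steps

Total: 7 steps. Longest linear sequence: 7 steps (1 to 2 to 4 to 7 to 8 to 9 to 10 to 14).

**Step 7 (benzannulation).**
- Premature sulfoxide elimination is the main hazard. If the cycloaddition is too slow below room temperature and has to be heated, the sulfoxide of the primary adduct 11 eliminates before the enone is unmasked. In 11 the allylic, methoxy-bearing H-5 can lie syn to sulfur, and its abstraction in place of H-8a leads to a C4a=C5 enol ether that cannot aromatise.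
- The reaction may also stall after the first C–C bond, giving a Michael adduct whose sulfoxide then eliminates without ring A.
- The allylic sulfoxide 12 can shift reversibly to a sulfenate, which is harmless only while no thiophile is present.
- The sulfenic acid set free may attack the electron-rich phenol or the alkenes.
- Fallback, from 10, returning at 12: ring A is built stepwise by ionic chemistry. The methyl-side lithium enolate of 4,4-dimethoxybutan-2-one (LiN(iPr)2, THF, −78 °C) is added in a Michael reaction to C8a of 10; α-sulfinyl enones are good acceptors for enolates. This gives (2S)-2-Ar-6-(4,4-dimethoxy-2-oxobutyl)-5-(phenylsulfinyl)tetrahydro-4H-pyran-4-one F1, which is kept below 0 °C. Acid (TFA or BF3·OEt2, CH2Cl2, 0 °C) ionises the acetal, the β-keto sulfoxide carbon C4a closes ring A on the oxocarbenium carbon (C4a–C5), and loss of the second methanol gives 12. The route then continues as in step 7. No intermediate on this path has a sulfoxide beside an sp3 C5–H.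

**Step 3 (key step).**
- Facial selectivity may be insufficient or of the opposite sense, since the active titanium species is sensitive to water and to the BINOL:Ti ratio.
- Turnover may be slow with a lipophilic, moderately electrophilic aldehyde.
- During the acid stage the benzylic C2–O1 bond of 7 may ionise in part, which would erode the enantiomeric purity.
- Acid may promote cyclisation of a prenyl group onto the methoxy oxygen.
- Fallback, from 4, returning at 7: a reagent-controlled boron aldol reaction replaces the catalytic cycloaddition. (E)-4-Chlorobut-3-en-2-one is enolised with (+)-Ipc2BCl and iPr2NEt (Et2O, −78 °C) and added to 4; this antipode of the reagent is chosen for Si-face attack. Oxidative work-up gives (S,E)-1-chloro-5-hydroxy-5-Ar-pent-1-en-3-one F2. iPr2NEt in CH2Cl2 then closes the ring by addition of the hydroxyl to the chlorovinyl carbon and loss of chloride, giving 7 without an acid stage.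

**Step 2 (double prenylation).**
- Reductive elimination from the tertiary σ-allyl palladium complex at one or both positions would give branched (1,1-dimethylallyl) isomers that are hard to separate.
- Protodeboronation of 3 and stalling at the mono-coupled stage are further risks.
- Fallback, from 2, returning at 4: the regiochemical question is removed by coupling the unsubstituted allyl group and adjusting the alkene afterwards. Allylboronic acid pinacol ester, Pd(PPh3)4 and CsF in THF at 65 °C give 3,5-diallyl-4-methoxybenzaldehyde F3. Cross-metathesis with 2-methylbut-2-ene (second-generation Grubbs catalyst, (H2IMes)(PCy3)Cl2Ru=CHPh, CH2Cl2, rt to 40 °C) converts both allyl groups into prenyl groups and gives 4.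

**Step 4 (iodination).**
- Iodine may attack the prenyl alkenes. The most likely course is iodonium formation followed by ring closure through the neighbouring methoxy oxygen with loss of the methyl group, or hydroiodination once the buffer is used up.
- Fallback, from 7, returning at 9 (it also bypasses step 5): sulfur is brought in through an enolate, with no halogen electrophile and no thiol coupling. Conjugate reduction of 7 with LiBH(s-Bu)3 (THF, −78 °C) gives the C4/C4a enolate regiospecifically, and trapping with S-phenyl benzenethiosulfonate gives (2S)-2-Ar-5-(phenylsulfanyl)tetrahydro-4H-pyran-4-one F4. N-Chlorosuccinimide (CCl4, rt) chlorinates the sulfur-bearing carbon to (2S)-5-chloro-2-Ar-5-(phenylsulfanyl)tetrahydro-4H-pyran-4-one F5. 2,4,6-Collidine then removes hydrogen chloride toward the oxygen-bearing carbon and gives 9.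

## Further compounds

F1 | step 7 | (2S)-6-(4,4-dimethoxy-2-oxobutyl)-2-[4-methoxy-3,5-bis(3-methylbut-2-en-1-yl)phenyl]-5-(phenylsulfinyl)tetrahydro-4H-pyran-4-one | COc1c(CC=C(C)C)cc([C@@H]2CC(=O)C(S(=O)c3ccccc3)C(CC(=O)CC(OC)OC)O2)cc1CC=C(C)C
F2 | step 3 | (S,E)-1-chloro-5-hydroxy-5-[4-methoxy-3,5-bis(3-methylbut-2-en-1-yl)phenyl]pent-1-en-3-one | COc1c(CC=C(C)C)cc([C@@H](O)CC(=O)/C=C/Cl)cc1CC=C(C)C
F3 | step 2 | 3,5-diallyl-4-methoxybenzaldehyde | COc1c(CC=C)cc(C=O)cc1CC=C
F4 | step 4 | (2S)-2-[4-methoxy-3,5-bis(3-methylbut-2-en-1-yl)phenyl]-5-(phenylsulfanyl)tetrahydro-4H-pyran-4-one | COc1c(CC=C(C)C)cc([C@@H]2CC(=O)C(Sc3ccccc3)CO2)cc1CC=C(C)C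
F5 | step 4 | (2S)-5-chloro-2-[4-methoxy-3,5-bis(3-methylbut-2-en-1-yl)phenyl]-5-(phenylsulfanyl)tetrahydro-4H-pyran-4-one | COc1c(CC=C(C)C)cc([C@@H]2CC(=O)C(Cl)(Sc3ccccc3)CO2)cc1CC=C(C)C
A1 | alternative 1 | 2-[4-methoxy-3,5-bis(3-methylbut-2-en-1-yl)phenyl]-4-methylene-7-(triisopropylsilyloxy)-4H-1,3-benzodioxin (racemic at the acetal carbon) | C=C1OC(c2cc(CC=C(C)C)c(OC)c(CC=C(C)C)c2)Oc2cc(O[Si](C(C)C)(C(C)C)C(C)C)ccc12
A2 | alternative 1 | (S)-2-[4-methoxy-3,5-bis(3-methylbut-2-en-1-yl)phenyl]-7-(triisopropylsilyloxy)chroman-4-one | COc1c(CC=C(C)C)cc([C@@H]2CC(=O)c3ccc(O[Si](C(C)C)(C(C)C)C(C)C)cc3O2)cc1CC=C(C)C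
A3 | alternative 2 | 2-methoxy-1,3-bis(3-methylbut-2-en-1-yl)-5-vinylbenzene | COc1c(CC=C(C)C)cc(C=C)cc1CC=C(C)C
A4 | alternative 2 | 2-hydroxy-4-(triisopropylsilyloxy)benzaldehyde | O=Cc1ccc(O[Si](C(C)C)(C(C)C)C(C)C)cc1O
A5 | alternative 2 | (2S,4S)-cis-4-methoxy-2-[4-methoxy-3,5-bis(3-methylbut-2-en-1-yl)phenyl]-7-(triisopropylsilyloxy)chroman | COc1c(CC=C(C)C)cc([C@@H]2C[C@H](OC)c3ccc(O[Si](C(C)C)(C(C)C)C(C)C)cc3O2)cc1CC=C(C)C
A6 | alternative 3 | allyl (S)-3-hydroxy-3-[4-methoxy-3,5-bis(3-methylbut-2-en-1-yl)phenyl]propanoate | COc1c(CC=C(C)C)cc([C@@H](O)CC(=O)OCC=C)cc1CC=C(C)C
A7 | alternative 3 | methyl 2-fluoro-4-(methoxymethoxy)benzoate | COCOc1ccc(C(=O)OC)c(F)c1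
A8 | alternative 3 | allyl (2S,3R)-trans-7-(methoxymethoxy)-2-[4-methoxy-3,5-bis(3-methylbut-2-en-1-yl)phenyl]-4-oxochroman-3-carboxylate (C3 epimerisable) | COc1c(CC=C(C)C)cc([C@@H]2[C@@H](C(=O)OCC=C)C(=O)c3ccc(OCOC)cc3O2)cc1CC=C(C)C
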